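**Retrosynthetic overview**
1. No ring is built: the indole 1, the mirror-symmetric dibrominated imide 2 and the imidazole are bought intact. Only the two C–C bonds flanking the imide C=C are made.
2. First bond made (key step): imide C4–indole C3, by addition–elimination of the N-magnesio indole 3 on 2. This breaks the symmetry of 2 and leaves one C–Br in monobromide 4.
3. Second bond made (the first one cut in the retrosynthesis): imide C3–imidazole C5, by Pd-catalysed C5–H arylation of 1-methylimidazole 5 with 4, giving target 6.
4. Order: indole first, because the indolyl group tames the remaining bromo-enone so that nucleophilic 5 is less likely to quaternise on it; imidazole last; no protecting groups.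

Assumption: the target has no stereocentre and no stereogenic double bond (its only C=C is inside the five-membered imide ring), so the SMILES given is the single stereoisomer and no stereocontrol is needed.

**Route**

Step 1
Reactants: 1 6-bromo-1H-indole; 2 3,4-dibromo-1H-pyrrole-2,5-dione (2,3-dibromomaleimide)
Product: 4 3-bromo-4-(6-bromo-1H-indol-3-yl)-1H-pyrrole-2,5-dione, via (6-bromoindol-1-yl)magnesium bromide 3 (not isolated)
Conditions: 1 (3.0 equiv), EtMgBr (2.9 equiv), THF, 0 → 45 °C, 45 min; then 2 (1.0 equiv) in THF, 0 °C → rt, 3 h; aq NH4Cl; excess 1 recovered on silica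
Reagents that add atoms: ethylmagnesium bromide, CC[Mg]Br (supplies the MgBr of intermediate 3; none of its atoms remains in 4)
Why: Steglich-type indolyl Grignard addition–elimination (vinylic substitution), in which ambident 3 attacks a bromo-enone carbon of 2 through C3, bromide leaves and the 3H-indole tautomerises, while the mono-adduct sits in THF as a doubly metalated push–pull salt that resists a second attack, so the symmetry of 2 is broken at the mono-substitution stage (one equivalent of 3 is spent on the imide N–H and one on the product indole N–H); no stereocentre is formed.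

Step 2
Reactants: 4 3-bromo-4-(6-bromo-1H-indol-3-yl)-1H-pyrrole-2,5-dione; 5 1-methyl-1H-imidazole
Product: 6 didemnimide D, 3-(6-bromo-1H-indol-3-yl)-4-(1-methyl-1H-imidazol-5-yl)-1H-pyrrole-2,5-dione
Conditions: 5 (4 equiv), Pd(OAc)2 (5 mol %), P(2-furyl)3 (10 mol %), KOAc (3 equiv), degassed DMA, 90 °C, Ar; dilute aq AcOH work-up
Reagents that add atoms: none
Why: Proposed new method: zerovalent palladium should insert into the electron-poor alkenyl C–Br of 4 far faster than into the electron-rich aryl C6–Br, and the alkenylpalladium acetate then metalates 5 at C5–H by acetate-assisted concerted metalation–deprotonation before reductive elimination (the weakly nucleophilic furylphosphine and the partly deprotonated imide suppress conjugate addition to the bromo-enone, and excess 5 suppresses double arylation), the closest known reaction type being the Pd(OAc)2-catalysed C5-selective direct C–H arylation of 1-methylimidazole with aryl bromides, alongside Stille and Suzuki couplings of 3-bromo-4-indolylmaleimides; no stereocentre is formed.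

**Compound list**
1 | 6-bromo-1H-indole (achiral) | Brc1ccc2cc[nH]c2c1 | starting material
2 | 3,4-dibromo-1H-pyrrole-2,5-dione (2,3-dibromomaleimide, achiral) | O=C1NC(=O)C(Br)=C1Br | starting material
3 | (6-bromo-1H-indol-1-yl)magnesium bromide (achiral, not isolated) | Br[Mg]n1ccc2ccc(Br)cc21 | intermediate
4 | 3-bromo-4-(6-bromo-1H-indol-3-yl)-1H-pyrrole-2,5-dione (achiral) | O=C1NC(=O)C(c2c[nH]c3cc(Br)ccc23)=C1Br | intermediate
5 | 1-methyl-1H-imidazole (achiral) | Cn1ccnc1 | starting material
6 | didemnimide D, 3-(6-bromo-1H-indol-3-yl)-4-(1-methyl-1H-imidazol-5-yl)-1H-pyrrole-2,5-dione (achiral) | Cn1cncc1C1=C(c2c[nH]c3cc(Br)ccc23)C(=O)NC1=O | target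

**Step count and risks**
Total step count: 2. Longest linear sequence: 2 steps (1 + 2 → 4, then 4 + 5 → 6).

The route has only two steps, so both are ranked below, and the more fragile one, step 2, appears twice, once for each of its two independent failure modes.

Risk 1, step 2 (C–H coupling loses to N3-quaternisation of 5 on the bromo-enone, or C2/C5 mixtures form). The fallback sets out from 4 and comes back at 6. It gives up C–H activation and fixes the regiochemistry with tin: Stille coupling of 4 with commercial 1-methyl-5-(tributylstannyl)-1H-imidazole F1 (Pd(PPh3)4 5 mol %, CuI 10 mol %, DMF, 70 °C) gives 6 directly. The base-free medium keeps the imide neutral and the alkenyl bromide reactive, and the C6–Br should be untouched at this temperature.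

Risk 2, step 1 (the N-magnesiated imide 2 is too poor an acceptor, or bis-indolylation and poor mass balance). The fallback sets out from 2 and comes back at 4. The imide nitrogen is masked first: Mitsunobu N-alkylation of 2 with 2,4-dimethoxybenzyl alcohol (PPh3, DIAD, THF, 0 °C → rt) gives 3,4-dibromo-1-[(2,4-dimethoxyphenyl)methyl]-1H-pyrrole-2,5-dione F2. The same Grignard reagent 3 (2.2 equiv, THF, 0 °C → rt) then gives 3-bromo-4-(6-bromo-1H-indol-3-yl)-1-[(2,4-dimethoxyphenyl)methyl]-1H-pyrrole-2,5-dione F3. Acidolysis of the benzyl group (TFA, anisole 5 equiv, 70 °C) returns 4.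

Risk 3, step 2 (palladium also inserts into the indole C6–Br, or the anionic imide or product 6 shuts the catalyst down, so that no cross-coupling at 4 is clean). The fallback sets out from 1 and comes back at 6. It avoids palladium and builds the imide ring instead. C3-acylation of 1 with oxalyl chloride (Et2O, 0 °C) gives 2-(6-bromo-1H-indol-3-yl)-2-oxoacetyl chloride F4, which is quenched in the same flask with MeOH to methyl 2-(6-bromo-1H-indol-3-yl)-2-oxoacetate F5. Perkin-type condensation of F5 with purchased 2-(1-methyl-1H-imidazol-5-yl)acetamide F6 (t-BuOK 3.5 equiv, THF, 0 °C → rt; conc. HCl quench) closes the maleimide and gives 6.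

**Further compounds**
F1 | step 2 | 1-methyl-5-(tributylstannyl)-1H-imidazole | CCCC[Sn](CCCC)(CCCC)c1cncn1C
F2 | step 1 | 3,4-dibromo-1-[(2,4-dimethoxyphenyl)methyl]-1H-pyrrole-2,5-dione | COc1ccc(CN2C(=O)C(Br)=C(Br)C2=O)c(OC)c1
F3 | step 1 | 3-bromo-4-(6-bromo-1H-indol-3-yl)-1-[(2,4-dimethoxyphenyl)methyl]-1H-pyrrole-2,5-dione | COc1ccc(CN2C(=O)C(Br)=C(c3c[nH]c4cc(Br)ccc34)C2=O)c(OC)c1
F4 | step 2 | 2-(6-bromo-1H-indol-3-yl)-2-oxoacetyl chloride | O=C(Cl)C(=O)c1c[nH]c2cc(Br)ccc12
F5 | step 2 | methyl 2-(6-bromo-1H-indol-3-yl)-2-oxoacetate | COC(=O)C(=O)c1c[nH]c2cc(Br)ccc12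
F6 | step 2 | 2-(1-methyl-1H-imidazol-5-yl)acetamide | Cn1cncc1CC(N)=O
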